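## Retrosynthetic overview

1. The target (all-cis) ⇐ its pentabenzyl ether by neutral hydrogenolysis; the aryl ketone ⇐ an all-cis indan-1-ylmethanol (oxidation, aryl Grignard addition, oxidation), so the enolisable C1 never meets base.
2. All-cis C1/C2/C3 array ⇐ syn-hydrogenation of a 1-substituted 2,3-diaryl-1H-indene from the face anti to its single stereocentre C1.
3. Indene ⇐ 2-aryl-indan-1-one + aryl organometallic, then dehydration; indanone ⇐ a 2,3-diaryl-butanoic acid by intramolecular Friedel–Crafts acylation.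
4. Acid ⇐ γ-nitro imide ⇐ key step: intermolecular Michael addition of the titanium enolate of an Evans arylacetyl imide to a nitrostyrene (forms C1–C2; C1 fixed by the auxiliary); CH2NO2 → CO2H.
5. Ring order: all benzene rings are bought; the only ring formed is the five-membered ring of the indane (Friedel–Crafts step).

Assumption: the SMILES is taken literally; its descriptors are (1R,2R,3R), which is the all-cis indane (C1 aroyl cis to both aryl groups), and this isomer is the one made.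

## Route

Step 1
Reactants: 1 methyl 2-(3,5-dihydroxyphenyl)acetate
Product: 2 methyl 2-[3,5-bis(benzyloxy)phenyl]acetate
Conditions: BnBr (2.3 equiv), K2CO3, DMF, rt
Reagents that add atoms: benzyl bromide, BrCc1ccccc1
Why: Williamson ether synthesis on the two phenols goes cleanly with carbonate, which is too weak to deprotonate the ester alpha-position.

Step 2
Reactants: 2 methyl 2-[3,5-bis(benzyloxy)phenyl]acetate
Product: 3 2-[3,5-bis(benzyloxy)phenyl]acetic acid
Conditions: LiOH, THF–H2O, rt; then 1 M HCl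
Reagents that add atoms: lithium hydroxide, [Li+].[OH-]
Why: Saponification of an unhindered methyl ester is reliable and leaves the benzyl ethers untouched.

Step 3
Reactants: 3 2-[3,5-bis(benzyloxy)phenyl]acetic acid; 4 (4R)-4-benzyl-1,3-oxazolidin-2-one
Product: 6 (4R)-4-benzyl-3-{[3,5-bis(benzyloxy)phenyl]acetyl}-1,3-oxazolidin-2-one, via mixed pivalic anhydride 5 (not isolated)
Conditions: PivCl, Et3N, THF, −20 °C; then 4, LiCl, −20 °C → rt
Reagents that add atoms: none
Why: N-Acylation of the Evans auxiliary through the mixed pivalic anhydride is the standard one-pot method for arylacetic acids, the auxiliary attacking only the unhindered acyl carbon.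

Step 4
Reactants: 7 3,5-bis(benzyloxy)benzaldehyde; 8 nitromethane
Product: 10 1,3-bis(benzyloxy)-5-[(E)-2-nitroethenyl]benzene, via nitroaldol adduct 9 (not isolated)
Conditions: MeNO2 (5 equiv), NH4OAc, AcOH, 100 °C
Reagents that add atoms: none
Why: Henry (nitroaldol) condensation followed by dehydration gives the conjugated nitrostyrene as the thermodynamic E isomer.

Step 5
Reactants: 6 (4R)-4-benzyl-3-{[3,5-bis(benzyloxy)phenyl]acetyl}-1,3-oxazolidin-2-one; 10 1,3-bis(benzyloxy)-5-[(E)-2-nitroethenyl]benzene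
Product: 12 (4R)-4-benzyl-3-{(2R,3R)-2,3-bis[3,5-bis(benzyloxy)phenyl]-4-nitrobutanoyl}-1,3-oxazolidin-2-one, via chlorotitanium Z-enolate 11 (not isolated)
Conditions: TiCl4 (1.05 equiv), i-Pr2NEt (1.1 equiv), CH2Cl2, −78 °C; then 10, TiCl4 (1.0 equiv), −78 → −20 °C; H2O quench
Reagents that add atoms: none
Why: In this Evans auxiliary-controlled intermolecular Michael addition the chelated Z-enolate is attacked by the TiCl4-activated nitroalkene on the face opposite the auxiliary benzyl group, fixing the alpha-carbon (future C1) as R, while the beta-carbon (future C2, expected mainly syn, 3R) is erased later, so its selectivity is immaterial.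

Step 6
Reactants: 12 (4R)-4-benzyl-3-{(2R,3R)-2,3-bis[3,5-bis(benzyloxy)phenyl]-4-nitrobutanoyl}-1,3-oxazolidin-2-one
Product: 13 (2R,3R)-2,3-bis[3,5-bis(benzyloxy)phenyl]-4-nitrobutan-1-ol
Conditions: LiBH4, H2O (1 equiv), Et2O–THF, 0 °C
Reagents that add atoms: none
Why: Reductive cleavage of the N-acyloxazolidinone by LiBH4 attacks the exocyclic carbonyl, spares the aliphatic nitro group and turns the imide alpha-carbon into a non-enolisable stereocentre.

Step 7
Reactants: 13 (2R,3R)-2,3-bis[3,5-bis(benzyloxy)phenyl]-4-nitrobutan-1-ol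
Product: 14 (2R,3R)-2,3-bis[3,5-bis(benzyloxy)phenyl]-4-nitrobutyl pivalate
Conditions: PivCl, pyridine, DMAP (cat.), CH2Cl2, 0 °C → rt
Reagents that add atoms: pivaloyl chloride, CC(C)(C)C(Cl)=O
Why: Acylation of the primary alcohol gives a bulky ester that survives acid, hydrogenation and carbonate, cannot lactonise onto the later acid chloride as a free hydroxyl or ether could, and later shields one face of the indene.

Step 8
Reactants: 14 (2R,3R)-2,3-bis[3,5-bis(benzyloxy)phenyl]-4-nitrobutyl pivalate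
Product: 15 (2R,3R)-2,3-bis[3,5-bis(benzyloxy)phenyl]-4-(pivaloyloxy)butanoic acid
Conditions: NaNO2 (3 equiv), AcOH (10 equiv), DMSO, 35 °C
Reagents that add atoms: sodium nitrite, [Na+].[O-]N=O
Why: This Nef-type oxidation of a primary nitroalkane to the carboxylic acid (nitrite/acetic acid, via the nitrolic acid) runs under weakly acidic conditions that leave the ester, the benzyl ethers and C3 alone, and any epimerisation at C2 is irrelevant.

Step 9
Reactants: 15 (2R,3R)-2,3-bis[3,5-bis(benzyloxy)phenyl]-4-(pivaloyloxy)butanoic acid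
Product: 18 {(1R,2S)-4,6-bis(benzyloxy)-2-[3,5-bis(benzyloxy)phenyl]-3-oxo-2,3-dihydro-1H-inden-1-yl}methyl pivalate, via acid chloride 16 (not isolated), via cis-indanone 17 (not isolated)
Conditions: (COCl)2, DMF (cat.), CH2Cl2, 0 °C → rt; then SnCl4 (1.1 equiv), CH2Cl2, −78 → −40 °C; then Et3N (0.2 equiv), CH2Cl2, rt
Reagents that add atoms: none
Why: Intramolecular Friedel–Crafts acylation closes the five-membered ring at the only reachable ortho position of the aryl group on C1 (activated by one ortho and one para benzyloxy group), and the amine then equilibrates the acidic C2 to the trans ketone while C1 is untouched.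

Step 10
Reactants: 18 {(1R,2S)-4,6-bis(benzyloxy)-2-[3,5-bis(benzyloxy)phenyl]-3-oxo-2,3-dihydro-1H-inden-1-yl}methyl pivalate; 19 [4-(benzyloxy)phenyl]magnesium bromide
Product: 21 {(1S)-4,6-bis(benzyloxy)-2-[3,5-bis(benzyloxy)phenyl]-3-[4-(benzyloxy)phenyl]-1H-inden-1-yl}methyl pivalate, via tertiary carbinol 20 (not isolated)
Conditions: 19 (2.5 equiv), CeCl3 (2.5 equiv), THF, −78 → −30 °C; H2O quench; then TsOH·H2O (5 mol%), PhMe, rt
Reagents that add atoms: none
Why: The weakly basic organocerium reagent (Imamoto conditions) adds 1,2 to the enolisable 2-aryl ketone faster than it deprotonates it or attacks the hindered pivalate, and E1 dehydration of the doubly benzylic carbinol can only give the C2=C3 alkene, leaving C1 as the sole stereocentre (same geometry; S only through a change in CIP priorities).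

Step 11
Reactants: 21 {(1S)-4,6-bis(benzyloxy)-2-[3,5-bis(benzyloxy)phenyl]-3-[4-(benzyloxy)phenyl]-1H-inden-1-yl}methyl pivalate
Product: 22 {(1R,2R,3R)-2-(3,5-dihydroxyphenyl)-4,6-dihydroxy-3-(4-hydroxyphenyl)-2,3-dihydro-1H-inden-1-yl}methyl pivalate
Conditions: H2 (4 atm), 10% Pd/C, EtOAc–MeOH, rt
Reagents that add atoms: none
Why: Heterogeneous catalytic hydrogenation adds both hydrogens syn on the indene face that carries the C1 hydrogen (anti to the pivaloyloxymethyl group), setting C2 and C3 with both aryl groups cis to the C1 substituent, while the five benzyl ethers are hydrogenolysed in the same operation.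

Step 12
Reactants: 22 {(1R,2R,3R)-2-(3,5-dihydroxyphenyl)-4,6-dihydroxy-3-(4-hydroxyphenyl)-2,3-dihydro-1H-inden-1-yl}methyl pivalate
Product: 23 {(1R,2R,3R)-4,6-bis(benzyloxy)-2-[3,5-bis(benzyloxy)phenyl]-3-[4-(benzyloxy)phenyl]-2,3-dihydro-1H-inden-1-yl}methyl pivalate
Conditions: BnBr (6 equiv), K2CO3, DMF, rt
Reagents that add atoms: benzyl bromide, BrCc1ccccc1
Why: Williamson etherification re-masks the five phenols with a group removable at the very end without acid or base, at a stage where no stereocentre is enolisable and the pivalate is inert to carbonate.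

Step 13
Reactants: 23 {(1R,2R,3R)-4,6-bis(benzyloxy)-2-[3,5-bis(benzyloxy)phenyl]-3-[4-(benzyloxy)phenyl]-2,3-dihydro-1H-inden-1-yl}methyl pivalate
Product: 24 {(1R,2R,3R)-4,6-bis(benzyloxy)-2-[3,5-bis(benzyloxy)phenyl]-3-[4-(benzyloxy)phenyl]-2,3-dihydro-1H-inden-1-yl}methanol
Conditions: i-Bu2AlH (3 equiv), CH2Cl2, −78 °C; Rochelle salt
Reagents that add atoms: none
Why: Reductive ester cleavage by the aluminium hydride frees the primary alcohol without touching aryl benzyl ethers or any stereocentre.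

Step 14
Reactants: 24 {(1R,2R,3R)-4,6-bis(benzyloxy)-2-[3,5-bis(benzyloxy)phenyl]-3-[4-(benzyloxy)phenyl]-2,3-dihydro-1H-inden-1-yl}methanol
Product: 25 (1R,2R,3R)-4,6-bis(benzyloxy)-2-[3,5-bis(benzyloxy)phenyl]-3-[4-(benzyloxy)phenyl]-2,3-dihydro-1H-indene-1-carbaldehyde
Conditions: Dess–Martin periodinane, NaHCO3, CH2Cl2, 0 °C; used crude
Reagents that add atoms: none
Why: Dess–Martin oxidation is fast and buffered, so the now enolisable, contra-thermodynamic C1 stereocentre is not epimerised.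

Step 15
Reactants: 25 (1R,2R,3R)-4,6-bis(benzyloxy)-2-[3,5-bis(benzyloxy)phenyl]-3-[4-(benzyloxy)phenyl]-2,3-dihydro-1H-indene-1-carbaldehyde; 19 [4-(benzyloxy)phenyl]magnesium bromide
Product: 26 {(1R,2R,3R)-4,6-bis(benzyloxy)-2-[3,5-bis(benzyloxy)phenyl]-3-[4-(benzyloxy)phenyl]-2,3-dihydro-1H-inden-1-yl}[4-(benzyloxy)phenyl]methanol (both carbinol epimers)
Conditions: 19 (1.5 equiv), THF, −78 °C; pH 7 buffer quench
Reagents that add atoms: none
Why: Grignard addition to the aldehyde at −78 °C outruns alpha-deprotonation, and the new carbinol centre needs no control because it is oxidised in the next step.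

Step 16
Reactants: 26 {(1R,2R,3R)-4,6-bis(benzyloxy)-2-[3,5-bis(benzyloxy)phenyl]-3-[4-(benzyloxy)phenyl]-2,3-dihydro-1H-inden-1-yl}[4-(benzyloxy)phenyl]methanol
Product: 27 {(1R,2R,3R)-4,6-bis(benzyloxy)-2-[3,5-bis(benzyloxy)phenyl]-3-[4-(benzyloxy)phenyl]-2,3-dihydro-1H-inden-1-yl}[4-(benzyloxy)phenyl]methanone
Conditions: Dess–Martin periodinane, NaHCO3, CH2Cl2, 0 °C → rt
Reagents that add atoms: none
Why: Dess–Martin oxidation of the benzylic carbinol gives the aryl ketone under buffered, non-enolising conditions, keeping the C1 aroyl group cis to the C2 aryl group.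

Step 17
Reactants: 27 {(1R,2R,3R)-4,6-bis(benzyloxy)-2-[3,5-bis(benzyloxy)phenyl]-3-[4-(benzyloxy)phenyl]-2,3-dihydro-1H-inden-1-yl}[4-(benzyloxy)phenyl]methanone
Product: 28 [(1R,2R,3R)-2-(3,5-dihydroxyphenyl)-4,6-dihydroxy-3-(4-hydroxyphenyl)-2,3-dihydro-1H-inden-1-yl](4-hydroxyphenyl)methanone
Conditions: H2 (1 atm), 10% Pd/C, EtOAc–THF, rt; filtration, no acid or base
Reagents that add atoms: none
Why: Catalytic hydrogenolysis cleaves the five aryl benzyl ethers at neutral pH much faster than a hindered, electron-rich aryl ketone is reduced, so the kinetic C1 configuration is never exposed to acid or base.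

## Compound list

1 | methyl 2-(3,5-dihydroxyphenyl)acetate | COC(=O)Cc1cc(O)cc(O)c1 | starting material
2 | methyl 2-[3,5-bis(benzyloxy)phenyl]acetate | COC(=O)Cc1cc(OCc2ccccc2)cc(OCc2ccccc2)c1 | intermediate
3 | 2-[3,5-bis(benzyloxy)phenyl]acetic acid | OC(=O)Cc1cc(OCc2ccccc2)cc(OCc2ccccc2)c1 | intermediate
4 | (4R)-4-benzyl-1,3-oxazolidin-2-one | O=C1N[C@H](Cc2ccccc2)CO1 | starting material
5 | [3,5-bis(benzyloxy)phenyl]acetic pivalic anhydride (not isolated) | CC(C)(C)C(=O)OC(=O)Cc1cc(OCc2ccccc2)cc(OCc2ccccc2)c1 | intermediate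
6 | (4R)-4-benzyl-3-{[3,5-bis(benzyloxy)phenyl]acetyl}-1,3-oxazolidin-2-one | O=C1OC[C@@H](Cc2ccccc2)N1C(=O)Cc1cc(OCc2ccccc2)cc(OCc2ccccc2)c1 | intermediate
7 | 3,5-bis(benzyloxy)benzaldehyde | O=Cc1cc(OCc2ccccc2)cc(OCc2ccccc2)c1 | starting material
8 | nitromethane | C[N+](=O)[O-] | starting material
9 | 1-[3,5-bis(benzyloxy)phenyl]-2-nitroethan-1-ol, racemic (not isolated) | OC(C[N+](=O)[O-])c1cc(OCc2ccccc2)cc(OCc2ccccc2)c1 | intermediate
10 | 1,3-bis(benzyloxy)-5-[(E)-2-nitroethenyl]benzene | [O-][N+](=O)/C=C/c1cc(OCc2ccccc2)cc(OCc2ccccc2)c1 | intermediate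
11 | trichlorotitanium (Z)-enolate of 6 (not isolated) | Cl[Ti](Cl)(Cl)O/C(=C\c1cc(OCc2ccccc2)cc(OCc2ccccc2)c1)N1C(=O)OC[C@H]1Cc1ccccc1 | intermediate
12 | (4R)-4-benzyl-3-{(2R,3R)-2,3-bis[3,5-bis(benzyloxy)phenyl]-4-nitrobutanoyl}-1,3-oxazolidin-2-one (major syn adduct; the 3-epimer converges at 18) | O=C1OC[C@@H](Cc2ccccc2)N1C(=O)[C@H]([C@@H](C[N+](=O)[O-])c1cc(OCc2ccccc2)cc(OCc2ccccc2)c1)c1cc(OCc2ccccc2)cc(OCc2ccccc2)c1 | intermediate
13 | (2R,3R)-2,3-bis[3,5-bis(benzyloxy)phenyl]-4-nitrobutan-1-ol | OC[C@H]([C@@H](C[N+](=O)[O-])c1cc(OCc2ccccc2)cc(OCc2ccccc2)c1)c1cc(OCc2ccccc2)cc(OCc2ccccc2)c1 | intermediate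
14 | (2R,3R)-2,3-bis[3,5-bis(benzyloxy)phenyl]-4-nitrobutyl pivalate | CC(C)(C)C(=O)OC[C@H]([C@@H](C[N+](=O)[O-])c1cc(OCc2ccccc2)cc(OCc2ccccc2)c1)c1cc(OCc2ccccc2)cc(OCc2ccccc2)c1 | intermediate
15 | (2R,3R)-2,3-bis[3,5-bis(benzyloxy)phenyl]-4-(pivaloyloxy)butanoic acid | CC(C)(C)C(=O)OC[C@H]([C@@H](C(O)=O)c1cc(OCc2ccccc2)cc(OCc2ccccc2)c1)c1cc(OCc2ccccc2)cc(OCc2ccccc2)c1 | intermediate
16 | (2R,3R)-2,3-bis[3,5-bis(benzyloxy)phenyl]-4-(pivaloyloxy)butanoyl chloride (not isolated) | CC(C)(C)C(=O)OC[C@H]([C@@H](C(Cl)=O)c1cc(OCc2ccccc2)cc(OCc2ccccc2)c1)c1cc(OCc2ccccc2)cc(OCc2ccccc2)c1 | intermediate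
17 | {(1R,2R)-4,6-bis(benzyloxy)-2-[3,5-bis(benzyloxy)phenyl]-3-oxo-2,3-dihydro-1H-inden-1-yl}methyl pivalate, cis (not isolated) | CC(C)(C)C(=O)OC[C@H]1c2cc(OCc3ccccc3)cc(OCc3ccccc3)c2C(=O)[C@H]1c1cc(OCc2ccccc2)cc(OCc2ccccc2)c1 | intermediate
18 | {(1R,2S)-4,6-bis(benzyloxy)-2-[3,5-bis(benzyloxy)phenyl]-3-oxo-2,3-dihydro-1H-inden-1-yl}methyl pivalate, trans | CC(C)(C)C(=O)OC[C@H]1c2cc(OCc3ccccc3)cc(OCc3ccccc3)c2C(=O)[C@@H]1c1cc(OCc2ccccc2)cc(OCc2ccccc2)c1 | intermediate
19 | [4-(benzyloxy)phenyl]magnesium bromide (THF solution) | Br[Mg]c1ccc(OCc2ccccc2)cc1 | starting material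
20 | {(1R,2S)-4,6-bis(benzyloxy)-2-[3,5-bis(benzyloxy)phenyl]-3-[4-(benzyloxy)phenyl]-3-hydroxy-2,3-dihydro-1H-inden-1-yl}methyl pivalate, C3 configuration not controlled (not isolated) | CC(C)(C)C(=O)OC[C@H]1c2cc(OCc3ccccc3)cc(OCc3ccccc3)c2C(O)(c2ccc(OCc3ccccc3)cc2)[C@@H]1c1cc(OCc2ccccc2)cc(OCc2ccccc2)c1 | intermediate
21 | {(1S)-4,6-bis(benzyloxy)-2-[3,5-bis(benzyloxy)phenyl]-3-[4-(benzyloxy)phenyl]-1H-inden-1-yl}methyl pivalate | CC(C)(C)C(=O)OC[C@H]1c2cc(OCc3ccccc3)cc(OCc3ccccc3)c2C(c2ccc(OCc3ccccc3)cc2)=C1c1cc(OCc2ccccc2)cc(OCc2ccccc2)c1 | intermediate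
22 | {(1R,2R,3R)-2-(3,5-dihydroxyphenyl)-4,6-dihydroxy-3-(4-hydroxyphenyl)-2,3-dihydro-1H-inden-1-yl}methyl pivalate, all-cis | CC(C)(C)C(=O)OC[C@H]1c2cc(O)cc(O)c2[C@@H](c2ccc(O)cc2)[C@H]1c1cc(O)cc(O)c1 | intermediate
23 | {(1R,2R,3R)-4,6-bis(benzyloxy)-2-[3,5-bis(benzyloxy)phenyl]-3-[4-(benzyloxy)phenyl]-2,3-dihydro-1H-inden-1-yl}methyl pivalate | CC(C)(C)C(=O)OC[C@H]1c2cc(OCc3ccccc3)cc(OCc3ccccc3)c2[C@@H](c2ccc(OCc3ccccc3)cc2)[C@H]1c1cc(OCc2ccccc2)cc(OCc2ccccc2)c1 | intermediate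
24 | {(1R,2R,3R)-4,6-bis(benzyloxy)-2-[3,5-bis(benzyloxy)phenyl]-3-[4-(benzyloxy)phenyl]-2,3-dihydro-1H-inden-1-yl}methanol | OC[C@H]1c2cc(OCc3ccccc3)cc(OCc3ccccc3)c2[C@@H](c2ccc(OCc3ccccc3)cc2)[C@H]1c1cc(OCc2ccccc2)cc(OCc2ccccc2)c1 | intermediate
25 | (1R,2R,3R)-4,6-bis(benzyloxy)-2-[3,5-bis(benzyloxy)phenyl]-3-[4-(benzyloxy)phenyl]-2,3-dihydro-1H-indene-1-carbaldehyde | O=C[C@H]1c2cc(OCc3ccccc3)cc(OCc3ccccc3)c2[C@@H](c2ccc(OCc3ccccc3)cc2)[C@H]1c1cc(OCc2ccccc2)cc(OCc2ccccc2)c1 | intermediate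
26 | {(1R,2R,3R)-4,6-bis(benzyloxy)-2-[3,5-bis(benzyloxy)phenyl]-3-[4-(benzyloxy)phenyl]-2,3-dihydro-1H-inden-1-yl}[4-(benzyloxy)phenyl]methanol, carbinol epimers | OC(c1ccc(OCc2ccccc2)cc1)[C@H]1c2cc(OCc3ccccc3)cc(OCc3ccccc3)c2[C@@H](c2ccc(OCc3ccccc3)cc2)[C@H]1c1cc(OCc2ccccc2)cc(OCc2ccccc2)c1 | intermediate
27 | {(1R,2R,3R)-4,6-bis(benzyloxy)-2-[3,5-bis(benzyloxy)phenyl]-3-[4-(benzyloxy)phenyl]-2,3-dihydro-1H-inden-1-yl}[4-(benzyloxy)phenyl]methanone | O=C(c1ccc(OCc2ccccc2)cc1)[C@H]1c2cc(OCc3ccccc3)cc(OCc3ccccc3)c2[C@@H](c2ccc(OCc3ccccc3)cc2)[C@H]1c1cc(OCc2ccccc2)cc(OCc2ccccc2)c1 | intermediate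
28 | [(1R,2R,3R)-2-(3,5-dihydroxyphenyl)-4,6-dihydroxy-3-(4-hydroxyphenyl)-2,3-dihydro-1H-inden-1-yl](4-hydroxyphenyl)methanone | O=C(c1ccc(O)cc1)[C@H]1c2cc(O)cc(O)c2[C@@H](c2ccc(O)cc2)[C@H]1c1cc(O)cc(O)c1 | target

## Step count and risks

Total steps: 17. Longest linear sequence: 16 steps (steps 1–3 and 5–17, from 1 to 28); step 4 is a one-step branch.

Most likely to fail, first: step 5. The titanium enolate of an arylacetyl imide may add sluggishly to the nitrostyrene, or the nitrostyrene may oligomerise under TiCl4. The fallback replaces auxiliary control by hydrogen-bond catalysis and sets out from 3. Acid 3 is condensed with 3,5-dimethylpyrazole (EDC·HCl, DMAP, CH2Cl2) to the acyl pyrazole 1-{[3,5-bis(benzyloxy)phenyl]acetyl}-3,5-dimethyl-1H-pyrazole F1. F1 adds to 10 under a cinchona-derived bifunctional urea catalyst (10 mol%, toluene, rt; the pseudoenantiomer giving the 2R series is chosen in a test run) to give the syn adduct (2R,3R)-2,3-bis[3,5-bis(benzyloxy)phenyl]-1-(3,5-dimethyl-1H-pyrazol-1-yl)-4-nitrobutan-1-one F2. NaBH4 (THF–MeOH, 0 °C) reduces this activated amide, and the route is rejoined at 13.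

Second: step 10. The ketone of 18 is electron-rich, flanked by a peri benzyloxy group and very easily enolised, so even the organocerium reagent may mostly return starting ketone. The fallback uses the enolisation instead of fighting it and sets out from 18. KN(SiMe3)2 (1.05 equiv) and PhNTf2 in THF at −78 °C give the enol triflate {(1S)-4,6-bis(benzyloxy)-2-[3,5-bis(benzyloxy)phenyl]-3-[(trifluoromethanesulfonyl)oxy]-1H-inden-1-yl}methyl pivalate F3. Base-free Negishi coupling (Pd(PPh3)4, THF, 50 °C) with [4-(benzyloxy)phenyl]zinc chloride F4, made from 19 and ZnCl2, then gives the indene; no carbonate or amine is present that could shift the indene double bond and racemise C1. The route is rejoined at 21.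

Third: step 17. Five hydrogenolyses must finish before the aryl ketone is reduced, and the product carries a C1 configuration that any base would epimerise to trans. The fallback sets out from 27 and removes the benzyl groups non-reductively with BCl3 and pentamethylbenzene as cation scavenger (CH2Cl2, −78 °C, cold MeOH quench), a Lewis-acid dealkylation that runs too cold for enolisation and cannot touch the ketone. It comes back at 28 directly and makes no new compound (F0).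

## Further compounds

F1 | step 5 | 1-{[3,5-bis(benzyloxy)phenyl]acetyl}-3,5-dimethyl-1H-pyrazole | Cc1cc(C)n(n1)C(=O)Cc1cc(OCc2ccccc2)cc(OCc2ccccc2)c1
F2 | step 5 | (2R,3R)-2,3-bis[3,5-bis(benzyloxy)phenyl]-1-(3,5-dimethyl-1H-pyrazol-1-yl)-4-nitrobutan-1-one | Cc1cc(C)n(n1)C(=O)[C@H]([C@@H](C[N+](=O)[O-])c1cc(OCc2ccccc2)cc(OCc2ccccc2)c1)c1cc(OCc2ccccc2)cc(OCc2ccccc2)c1
F3 | step 10 | {(1S)-4,6-bis(benzyloxy)-2-[3,5-bis(benzyloxy)phenyl]-3-[(trifluoromethanesulfonyl)oxy]-1H-inden-1-yl}methyl pivalate | CC(C)(C)C(=O)OC[C@H]1c2cc(OCc3ccccc3)cc(OCc3ccccc3)c2C(OS(=O)(=O)C(F)(F)F)=C1c1cc(OCc2ccccc2)cc(OCc2ccccc2)c1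
F4 | step 10 | [4-(benzyloxy)phenyl]zinc chloride | Cl[Zn]c1ccc(OCc2ccccc2)cc1
F0 | step 17 | none | none
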